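**Retrosynthetic overview**

1. Target 20 comes from flavone 19 (5-OMe, 2',5'-di-OBn). BCl3 does not spare aryl benzyl ethers, so the C5 methyl ether and both benzyl ethers are cleaved together in one operation and no separate hydrogenolysis is planned.
2. Ring C (the pyranone) is the only ring that is built. It is closed last through the O1–C2 bond, by 6-endo-dig addition of the phenol of ynone 18 to its alkyne.
3. Ynone 18 is cut into silyl triflate 9 and propiolic acid 15. In ring A the C4 acyl carbon sits on C4a and O1 on the neighbouring C8a, and C5 to C8 all carry methoxyls at this stage. The bonds C4a–C4 and C8a–O1 therefore come from insertion of the symmetric 3,4,5,6-tetramethoxybenzyne into the C–O bond of the acid.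
4. Triflate 9 derives from 1,2,3,4-tetramethoxybenzene (lithiation–borylation–oxidation, bromination, O-silylation, retro-Brook shift and triflation). Acid 15 derives from 2,5-dihydroxybenzaldehyde (double benzylation, Corey–Fuchs olefination, carboxylation).
5. Ring order: rings A and B are bought as benzenes; ring C follows after the key step.

Key step: step 8

Assumption: ynone 18 is treated as the isolated product of step 8; any part of it that closes to flavone 19 under the fluoride conditions is the product of step 9 and is carried along.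

**Route**

Step 1
Reactants: 1 1,2,3,4-tetramethoxybenzene
Product: 4 2,3,4,5-tetramethoxyphenol, via aryllithium 2 (not isolated), via dimethyl arylboronate 3 (not isolated)
Conditions: n-BuLi, TMEDA, THF, 0 °C to rt; B(OMe)3, −78 °C to rt; AcOH, 30% aq. H2O2, 0 °C to rt
Reagents that add atoms: n-butyllithium, [Li]CCCC (lithium of 2 only); trimethyl borate, COB(OC)OC (boron and two methoxyls of 3 only); hydrogen peroxide, OO (hydroxyl oxygen of 4)
Why: Methoxy-directed ortho-lithiation can only take place at the two equivalent ring C–H positions of 1, and borylation followed by peroxide oxidation of the C–B bond (aryl shift from boron to oxygen) converts the aryllithium into the phenol.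

Step 2
Reactants: 4 2,3,4,5-tetramethoxyphenol
Product: 5 2-bromo-3,4,5,6-tetramethoxyphenol
Conditions: NBS (1.0 equiv), dry CH2Cl2, −40 to 0 °C, dark, N2
Reagents that add atoms: N-bromosuccinimide, O=C1CCC(=O)N1Br
Why: Electrophilic aromatic bromination can only go to the single unsubstituted ring carbon, which is ortho to the hydroxyl, and one equivalent of NBS in dry solvent at low temperature should hold back oxidation to a quinone.

Step 3
Reactants: 5 2-bromo-3,4,5,6-tetramethoxyphenol
Product: 6 (2-bromo-3,4,5,6-tetramethoxyphenoxy)trimethylsilane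
Conditions: HMDS, THF, 70 °C; evaporation, crude used directly
Reagents that add atoms: hexamethyldisilazane, C[Si](C)(C)N[Si](C)(C)C
Why: O-silylation of a phenol with HMDS releases only ammonia, so the moisture-sensitive aryl silyl ether needed for the silyl shift can be used after simple evaporation.

Step 4
Reactants: 6 (2-bromo-3,4,5,6-tetramethoxyphenoxy)trimethylsilane
Product: 9 3,4,5,6-tetramethoxy-2-(trimethylsilyl)phenyl trifluoromethanesulfonate, via silyloxy aryllithium 7 (not isolated), via lithium silylphenoxide 8 (not isolated)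
Conditions: n-BuLi, THF, −100 to −78 °C; Tf2O, −100 to −78 °C
Reagents that add atoms: n-butyllithium, [Li]CCCC (lithium of 7 and 8 only); trifluoromethanesulfonic anhydride, O=S(=O)(OS(=O)(=O)C(F)(F)F)C(F)(F)F
Why: Bromine–lithium exchange gives aryllithium 7, whose carbanion takes the silyl group from the neighbouring oxygen (retro-Brook 1,3 O-to-C shift) to give phenoxide 8, which is triflated by Tf2O; this is the standard entry to ortho-silylaryl triflates.

Step 5
Reactants: 10 2,5-dihydroxybenzaldehyde; 11 benzyl bromide
Product: 12 2,5-bis(benzyloxy)benzaldehyde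
Conditions: BnBr (2.4 equiv in all), K2CO3 (3 equiv), DMF, 60 °C
Reagents that add atoms: benzyl bromide, BrCc1ccccc1 (second equivalent of 11, supplies the second benzyl group)
Why: Twofold Williamson etherification, in which each of the two phenoxides of 10 displaces bromide from one molecule of benzyl bromide, so two equivalents of 11 are consumed; the aldehyde is untouched by carbonate.

Step 6
Reactants: 12 2,5-bis(benzyloxy)benzaldehyde
Product: 13 1,4-bis(benzyloxy)-2-(2,2-dibromoethenyl)benzene
Conditions: CBr4, PPh3, CH2Cl2, 0 °C
Reagents that add atoms: carbon tetrabromide, BrC(Br)(Br)Br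
Why: First stage of the Corey–Fuchs sequence, a Wittig-type olefination of the aldehyde by the dibromomethylene ylide formed from CBr4 and PPh3.

Step 7
Reactants: 13 1,4-bis(benzyloxy)-2-(2,2-dibromoethenyl)benzene
Product: 15 3-[2,5-bis(benzyloxy)phenyl]prop-2-ynoic acid, via lithium acetylide 14 (not isolated)
Conditions: n-BuLi (2.1 equiv), THF, −78 °C; dry CO2, −78 °C to rt; 1 M HCl
Reagents that add atoms: n-butyllithium, [Li]CCCC (lithium of 14 only); carbon dioxide, O=C=O
Why: Second stage of the Corey–Fuchs sequence (bromine–lithium exchange and Fritsch–Buttenberg–Wiechell rearrangement) gives the lithium acetylide, which is carboxylated by CO2 in the same flask; the benzyl ethers tolerate n-BuLi at −78 °C.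

Step 8
Reactants: 9 3,4,5,6-tetramethoxy-2-(trimethylsilyl)phenyl trifluoromethanesulfonate; 15 3-[2,5-bis(benzyloxy)phenyl]prop-2-ynoic acid
Product: 18 3-[2,5-bis(benzyloxy)phenyl]-1-(2-hydroxy-3,4,5,6-tetramethoxyphenyl)prop-2-yn-1-one, via 3,4,5,6-tetramethoxybenzyne 16 (not isolated), via cesium aryl anion ester 17 (not isolated)
Conditions: 15 (1.0 equiv), 9 (1.5 equiv), CsF (4 equiv), dry THF, sealed tube, 125 °C; aq. NH4Cl
Reagents that add atoms: cesium fluoride, [Cs+].[F-] (counter-ion of 17 only)
Why: Fluoride removes the silyl group of 9 and triflate leaves, giving the symmetric aryne 16, while CsF turns acid 15 into its cesium carboxylate, whose oxygen adds to one aryne carbon (the future C8a–O1 bond) to give the ortho-metalated aryl ester 17. The carbanion of 17 then attacks its own ester carbonyl through a four-membered alkoxide that opens to the phenoxide of ketone 18 (the future C4a–C4 bond), a 1,3 O-to-C acyl shift of the anionic Fries type. The closest known reaction is the fluoride-mediated insertion of arynes from ortho-silylaryl triflates into the C–O bond of carboxylic acids to give ortho-hydroxyaryl ketones, which is documented for arylpropiolic acids. No ring is closed and no stereocenter is created in this step. Site selectivity on the aryne needs no control because both aryne carbons have a methoxy neighbour and are equivalent, and these methoxyls also activate the aryne inductively. The selectivity that must be secured is acyl shift over protonation of 17 to the plain aryl ester, and for this the acid proton is bound by the excess CsF as CsHF2, THF offers no acidic C–H, and the high temperature favours the strained four-membered transition state.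

Step 9
Reactants: 18 3-[2,5-bis(benzyloxy)phenyl]-1-(2-hydroxy-3,4,5,6-tetramethoxyphenyl)prop-2-yn-1-one
Product: 19 2-[2,5-bis(benzyloxy)phenyl]-5,6,7,8-tetramethoxy-4H-chromen-4-one
Conditions: K2CO3, dry acetone, reflux
Reagents that add atoms: none
Why: 6-endo-dig oxa-Michael addition of the phenoxide to the β-carbon of the ynone closes ring C, and in an aprotic medium with a carbonate base this mode is preferred over 5-exo-dig closure to the aurone.

Step 10
Reactants: 19 2-[2,5-bis(benzyloxy)phenyl]-5,6,7,8-tetramethoxy-4H-chromen-4-one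
Product: 20 5,2',5'-trihydroxy-6,7,8-trimethoxyflavone
Conditions: BCl3 (1 M in CH2Cl2, 8 equiv), pentamethylbenzene (6 equiv), CH2Cl2, −78 to 0 °C; MeOH quench, degassed aqueous work-up under argon
Reagents that add atoms: none
Why: BCl3 cleaves aryl benzyl ethers at low temperature, with pentamethylbenzene taking up the benzyl cations by Friedel–Crafts alkylation, and on warming it removes only the C5 methyl ether, because boron chelated between the C4 carbonyl oxygen and O5 activates that methyl toward chloride while the 6-, 7- and 8-methoxyls have no such chelate.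

**Compound list**

1 | 1,2,3,4-tetramethoxybenzene | COc1ccc(OC)c(OC)c1OC | starting material
2 | (2,3,4,5-tetramethoxyphenyl)lithium | [Li]c1cc(OC)c(OC)c(OC)c1OC | intermediate
3 | dimethyl (2,3,4,5-tetramethoxyphenyl)boronate | COB(OC)c1cc(OC)c(OC)c(OC)c1OC | intermediate
4 | 2,3,4,5-tetramethoxyphenol | Oc1cc(OC)c(OC)c(OC)c1OC | intermediate
5 | 2-bromo-3,4,5,6-tetramethoxyphenol | Oc1c(Br)c(OC)c(OC)c(OC)c1OC | intermediate
6 | (2-bromo-3,4,5,6-tetramethoxyphenoxy)trimethylsilane | C[Si](C)(C)Oc1c(Br)c(OC)c(OC)c(OC)c1OC | intermediate
7 | [3,4,5,6-tetramethoxy-2-(trimethylsilyloxy)phenyl]lithium | [Li]c1c(O[Si](C)(C)C)c(OC)c(OC)c(OC)c1OC | intermediate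
8 | lithium 3,4,5,6-tetramethoxy-2-(trimethylsilyl)phenoxide | [Li+].[O-]c1c([Si](C)(C)C)c(OC)c(OC)c(OC)c1OC | intermediate
9 | 3,4,5,6-tetramethoxy-2-(trimethylsilyl)phenyl trifluoromethanesulfonate | COc1c(OC)c(OC)c(OS(=O)(=O)C(F)(F)F)c([Si](C)(C)C)c1OC | intermediate
10 | 2,5-dihydroxybenzaldehyde | O=Cc1cc(O)ccc1O | starting material
11 | benzyl bromide | BrCc1ccccc1 | starting material
12 | 2,5-bis(benzyloxy)benzaldehyde | O=Cc1cc(OCc2ccccc2)ccc1OCc1ccccc1 | intermediate
13 | 1,4-bis(benzyloxy)-2-(2,2-dibromoethenyl)benzene | BrC(Br)=Cc1cc(OCc2ccccc2)ccc1OCc1ccccc1 | intermediate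
14 | {[2,5-bis(benzyloxy)phenyl]ethynyl}lithium | [Li]C#Cc1cc(OCc2ccccc2)ccc1OCc1ccccc1 | intermediate
15 | 3-[2,5-bis(benzyloxy)phenyl]prop-2-ynoic acid | OC(=O)C#Cc1cc(OCc2ccccc2)ccc1OCc1ccccc1 | intermediate
16 | 3,4,5,6-tetramethoxybenzyne | COC1=C(OC)C(OC)=C(OC)C#C1 | intermediate
17 | cesium 2-({3-[2,5-bis(benzyloxy)phenyl]prop-2-ynoyl}oxy)-3,4,5,6-tetramethoxybenzen-1-ide | COc1c(OC)c(OC)c(OC)c(OC(=O)C#Cc2cc(OCc3ccccc3)ccc2OCc2ccccc2)[c-]1.[Cs+] | intermediate
18 | 3-[2,5-bis(benzyloxy)phenyl]-1-(2-hydroxy-3,4,5,6-tetramethoxyphenyl)prop-2-yn-1-one | COc1c(OC)c(OC)c(C(=O)C#Cc2cc(OCc3ccccc3)ccc2OCc2ccccc2)c(O)c1OC | intermediate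
19 | 2-[2,5-bis(benzyloxy)phenyl]-5,6,7,8-tetramethoxy-4H-chromen-4-one | COc1c(OC)c(OC)c2c(=O)cc(-c3cc(OCc4ccccc4)ccc3OCc3ccccc3)oc2c1OC | intermediate
20 | 5,2',5'-trihydroxy-6,7,8-trimethoxyflavone | COc1c(OC)c(O)c2c(=O)cc(-c3cc(O)ccc3O)oc2c1OC | target

**Totals**

Total step count: 10.
Longest linear sequence: 7 steps (steps 1, 2, 3, 4, 8, 9, 10).

**Steps most likely to fail**

Step 8. The aryl anion may be protonated before the acyl shift, so that only O-arylation takes place. The propiolate may also lose CO2 at 125 °C, the product phenoxide may add to a second aryne, and the congested ring may slow the four-membered acyl transfer. The fallback drops the aryne and uses the classical chalcone route. It sets out from phenol 4 and aldehyde 12 and comes back at flavone 19. Phenol 4 would be C-acetylated at its only free ring position with AcOH and BF3·OEt2 at 80 °C to give 1-(2-hydroxy-3,4,5,6-tetramethoxyphenyl)ethan-1-one F1. Claisen–Schmidt condensation of this ketone with aldehyde 12 (KOH, EtOH, rt) should give (E)-3-[2,5-bis(benzyloxy)phenyl]-1-(2-hydroxy-3,4,5,6-tetramethoxyphenyl)prop-2-en-1-one F2. Oxidative cyclisation of the chalcone with catalytic I2 in DMSO at 130 °C would then deliver flavone 19.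

Step 2. NBS may oxidise the very electron-rich phenol to a quinone in competition with ring bromination. The fallback avoids halogenation and installs silicon by directed metalation. It sets out from phenol 4 and comes back at triflate 9. Phenol 4 would be treated with isopropyl isocyanate and Et3N in CH2Cl2 to give 2,3,4,5-tetramethoxyphenyl propan-2-ylcarbamate F3. In-situ N-silylation (TBSOTf, TMEDA, Et2O), carbamate-directed ortho-lithiation at the only ortho C–H (n-BuLi, TMEDA, −78 °C) and a TMSCl quench should give 2,3,4,5-tetramethoxy-6-(trimethylsilyl)phenyl propan-2-ylcarbamate F4. Cleavage of the carbamate with Et2NH and DBU in MeCN at 40 °C would release 3,4,5,6-tetramethoxy-2-(trimethylsilyl)phenol F5 in the flask, which would be triflated there with PhNTf2 to give 9.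

Step 10. Demethylation may run on to the 6-methoxyl once the boron chelate at O5 has formed. Benzyl cations that escape the scavenger may alkylate the hydroquinone ring, and the free hydroquinone may be oxidised by air during work-up. The fallback separates the two deprotections and uses different reagents for each. It sets out from flavone 19 and comes back at target 20. Hydrogenolysis (H2, 10% Pd/C, EtOAc/THF, rt) should remove only the benzyl groups and give 2-(2,5-dihydroxyphenyl)-5,6,7,8-tetramethoxy-4H-chromen-4-one F6. Chelation-controlled cleavage of the C5 methyl ether with AlCl3 in MeCN under argon would then give 20.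

**Further compounds**

F1 | step 8 | 1-(2-hydroxy-3,4,5,6-tetramethoxyphenyl)ethan-1-one | CC(=O)c1c(O)c(OC)c(OC)c(OC)c1OC
F2 | step 8 | (E)-3-[2,5-bis(benzyloxy)phenyl]-1-(2-hydroxy-3,4,5,6-tetramethoxyphenyl)prop-2-en-1-one | COc1c(OC)c(OC)c(C(=O)/C=C/c2cc(OCc3ccccc3)ccc2OCc2ccccc2)c(O)c1OC
F3 | step 2 | 2,3,4,5-tetramethoxyphenyl propan-2-ylcarbamate | CC(C)NC(=O)Oc1cc(OC)c(OC)c(OC)c1OC
F4 | step 2 | 2,3,4,5-tetramethoxy-6-(trimethylsilyl)phenyl propan-2-ylcarbamate | CC(C)NC(=O)Oc1c([Si](C)(C)C)c(OC)c(OC)c(OC)c1OC
F5 | step 2 | 3,4,5,6-tetramethoxy-2-(trimethylsilyl)phenol | Oc1c([Si](C)(C)C)c(OC)c(OC)c(OC)c1OC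
F6 | step 10 | 2-(2,5-dihydroxyphenyl)-5,6,7,8-tetramethoxy-4H-chromen-4-one | COc1c(OC)c(OC)c2c(=O)cc(-c3cc(O)ccc3O)oc2c1OC
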